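**Numbering convention.** Benzo[7]annulene locants are used for every compound: C1–C4 aromatic, C4a, C5 (the future spiro carbon), C6 (CH2), C7, C8, C9, C9a. Ring A is the arene, ring B the seven-membered ring, ring C the spiro six-membered ring (primed locants, C1' = C5).

## Analysis of the target

The target has three rings: a 2,3,4-trimethoxybenzene (ring A), a seven-membered carbocycle fused to it (ring B) and a 3',5'-dimethoxycyclohexa-2',5'-dien-4'-one (ring C) that shares C5 with ring B. Ring B carries three contiguous stereocentres, C7 (R, methyl), C8 (S, methyl) and C9 (R, acetoxy). The substituents alternate faces, so the two methyls are trans, and the acetoxy group is trans to the C8 methyl and cis to the C7 methyl. C5 is quaternary but not stereogenic, because ring C has a mirror plane through C1' and C4'. The sensitive groups are the cross-conjugated dienone (a Michael acceptor, reducible, prone to dienone–phenol rearrangement in strong acid) and the benzylic acetate at C9, which is para to the C3 methoxy group and can ionise. The difficulty is twofold: three adjacent stereocentres on a flexible seven-membered ring, and a quaternary spiro carbon wedged between the C4 methoxy group and two rings. The feature used here is that C9 is a benzylic carbinol. At the ketone oxidation level C7 and C8 are the β- and α-carbons of an aryl ketone, so a C7=C8 enone in ring B is one precursor for both methyl-bearing centres. If C5 then carries two identical ester groups, that enone has no stereocentre at all.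

## Retrosynthetic reasoning

**Acetate and silyl ether.** The C9–O acyl bond of 25 is cut first to give alcohol 24, which is the desilylation product of 23. An acetate would not survive the hydride, enolate and hot-salt steps between the key step and the dienone. C9–O therefore travels as a silyl ether and the ester is put on last.

**Second methoxy-enone half of ring C.** In 23 the C5'–OCH3 bond is cut to give diosphenol 22. Removing the C5' oxygen and the C5'=C6' unsaturation then leads to the mono-methoxy enone 20. This is preferred to making the symmetric dienone in one stroke because 20 has a single enolisable position (C5'; C1' is quaternary), so oxygenation is site-defined. The gain is convergence: 20 is a pair of spiro epimers, and both become one compound once ring C is symmetric.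

**Ring C.** Cutting C5–C6' and the C2'=C3' double bond of 20 gives aldehyde 16 and vinyl ketone 17. The cut is placed at the quaternary carbon because an α-aryl aldehyde enolate is a good donor for a quaternising Michael addition. The aldol condensation that follows can only close a six-membered ring through the methoxy-bearing carbon. The forward reaction must form a congested C–C bond next to the C4 methoxy group; its configuration at C5 does not matter.

**Oxidation level at C5.** Aldehyde 16 comes from alcohol 15 and ester 14, and 14 from the geminal diester 13 by loss of one methoxycarbonyl group. The second ester exists only to keep the earlier enone achiral and is discarded once the stereocentres are in place.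

**C9.** 13 is the silyl ether of 12, and cutting the C9–H bond of 12 gives ketone 11. The reduction must put the hydroxyl trans to the C8 methyl. A reagent-controlled hydride transfer to the aryl ketone is planned so that the outcome does not rest on the conformation of ring B.

**C7 and C8 (key disconnection).** Both C–CH3 bonds of 11 are cut, C7–CH3 as a conjugate addition and C8–CH3 as an enolate alkylation, which gives enone 9. Cutting here and not at ring bonds means the stereocentres are set on a finished, achiral carbocycle by one catalyst.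

**Ring B.** Enone 9 is the dehydrogenation product of ketone 7 (through 8). In 7 the C9–C9a bond is cut, which corresponds to intramolecular acylation of the arene by acid 6, itself from 5. C9a is the only free ortho position next to the quaternary carbon and is para to the central methoxy group, so the tether fixes the regiochemistry. Bringing C9 in on the arene first would instead need a coupling at a doubly ortho-substituted aryl carbon and would later place a C9 alkoxide next to the malonate esters.

**Chain and arene.** The C5–C6 bond of 5 is cut to arylmalonate 3 and bromo ester 4, and the C4a–C5 bond of 3 to aryl bromide 1 and malonate 2. All bonds to C5 in the precursor are thus made by malonate chemistry.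

## Alternatives that were turned down

**Alternative 1: spiroannulation as the central step.**
- Disconnection: C5–C6' and C2'=C3' of ring C.
- Forward step: the enolate of aldehyde 16 adds to vinyl ketone 17 and the adduct condenses to the spiro methoxy-enone A1 (one spiro epimer of 20).
- For it: it attacks the hardest skeletal feature, the quaternary carbon beside the C4 methoxy group, in one two-bond, ring-forming operation, and the spiro configuration is irrelevant. On this point it is not weaker than the chosen plan, which uses the same annulation as step 11.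
- Against it: it creates none of the three stereocentres of the target. It presupposes an aldehyde that already holds C7, C8 and C9, so the stereochemical problem is only moved.
- Comparison: step economy is the same because the endgame is shared. The chosen strategy additionally says how the stereotriad arises, and it places the uncertain step early on an achiral compound that is four steps from commercial material.

**Alternative 2: carbonyl ylide cycloaddition.**
- Disconnection: C9–C8 and C6–C7 of ring B.
- Forward step: Rh2(OAc)4 converts diazo ketone A2 into the benzopyrylium olate A3, which adds across crotonoyl imide A4 under a chiral Yb(OTf)3–pybox catalyst to give the oxygen-bridged cycloadduct A5.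
- For it: it is stronger than the chosen key step in bonds and stereocentres per operation. Ring B, C7, C8 and C9 with its oxygen all arise at once, and the endo-acyl/exo-methyl arrangement maps onto the required alternating triad.
- Against it:
  - C8 arrives as an acyl group that must be taken down to methyl (reduction, activation, deoxygenation).
  - The bridge must be opened at C6–O only.
  - C5 arrives as a ketone, so a one-carbon homologation is needed before ring C can be built.
  - A2 carries its diazoacetyl group between a methoxy and a formyl group and is itself several steps away.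
  - Enantioselection requires the chiral Lewis acid pathway to outrun the achiral rhodium-bound ylide, and the three methoxy groups change the frontier orbitals of A3.
- Comparison: the chosen strategy forms fewer bonds in its key step, but both methyls arrive at the final oxidation level and C5 already carries the ester handle for ring C.

**Alternative 3: aryne insertion with ring expansion.**
- Disconnection: C9a–C9 and C4a–C5.
- Forward step: silyl triflate A6 and CsF release aryne A7, which inserts into the ketone–α-carbon bond of the trans-dimethyl β-keto ester A8 to give benzo-fused keto ester A9.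
- For it: ring B is assembled in one step from two fragments, which is more convergent than the three steps used here. The regiochemistry is favourable, since the carbon nucleophile adds to the aryne carbon remote from the methoxy group.
- Against it:
  - The step controls no stereocentre. C7 and C8 must be set beforehand in A8, which needs its own asymmetric synthesis, and C9 emerges as an epimerisable CH–CO2CH3.
  - C9 bears carbon instead of oxygen. Replacing the ester by an acetoxy group at a benzylic centre goes through radical or cationic intermediates, so the configuration is lost.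
  - C5 is again a ketone that needs homologation, and A6 is a multi-step building block.
- Comparison: the chosen strategy keeps C9 as a ketone, so the C–O stereocentre comes from one reduction, and it sets C7 and C8 catalytically on an achiral substrate.

Key step: step 5

**Assumptions.** (i) The Josiphos ligand enantiomer that delivers methyl to the C7 face leading to the (7R) series is assigned by a test reaction. Both antipodes are commercially available. (ii) Vinyl ketone 17 is taken as a purchasable, stabilised reagent that is distilled before use.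

## Route

Step 1
Reactants: 1 1-bromo-2,3,4-trimethoxybenzene; 2 dimethyl malonate
Product: 3 dimethyl 2-(2,3,4-trimethoxyphenyl)malonate
Conditions: Pd(OAc)2 (2 mol%), P(t-Bu)3·HBF4 (4 mol%), K3PO4, toluene, 80 °C
Reagents that add atoms: none
Why: Palladium-catalysed α-arylation of a malonate: oxidative addition of the aryl bromide to zerovalent palladium, exchange with the potassium malonate and reductive elimination from the bulky electron-rich phosphine complex. A single ortho methoxy group is tolerated, and the more acidic product is not arylated twice.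

Step 2
Reactants: 3 dimethyl 2-(2,3,4-trimethoxyphenyl)malonate; 4 tert-butyl 4-bromobutanoate
Product: 5 4-tert-butyl 1,1-dimethyl 1-(2,3,4-trimethoxyphenyl)butane-1,1,4-tricarboxylate
Conditions: NaH, DMF, 0 °C; then 4, NaI (cat.), 60 °C
Reagents that add atoms: none
Why: SN2 alkylation of the stabilised arylmalonate anion by a primary bromide forms the C5–C6 bond. The malonate anion is too weak a base to enolise the tert-butyl ester, so self-cyclisation of 4 should not compete.

Step 3
Reactants: 5 4-tert-butyl 1,1-dimethyl 1-(2,3,4-trimethoxyphenyl)butane-1,1,4-tricarboxylate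
Product: 7 dimethyl 2,3,4-trimethoxy-9-oxo-6,7,8,9-tetrahydro-5H-benzo[7]annulene-5,5-dicarboxylate, via carboxylic acid 6 (not isolated)
Conditions: TFA, CH2Cl2, rt; evaporate; then Eaton's reagent (P2O5 in MeSO3H), rt
Reagents that add atoms: none
Why: Acidolysis removes only the tert-butyl ester, and acid 6 is then activated for an intramolecular Friedel–Crafts acylation. C9a is the only ortho position available and is para to the C3 methoxy group, and the geminal diester favours the seven-membered closure.

Step 4
Reactants: 7 dimethyl 2,3,4-trimethoxy-9-oxo-6,7,8,9-tetrahydro-5H-benzo[7]annulene-5,5-dicarboxylate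
Product: 9 dimethyl 2,3,4-trimethoxy-9-oxo-6,9-dihydro-5H-benzo[7]annulene-5,5-dicarboxylate, via trimethylsilyl enol ether 8 (not isolated)
Conditions: TMSOTf, Et3N, CH2Cl2, 0 °C; then Pd(OAc)2 (1.05 equiv), MeCN, rt
Reagents that add atoms: none
Why: Saegusa–Ito oxidation: only C8 is enolisable, silyl enol ether 8 gives a divalent palladium enolate, and β-hydride elimination from C7 gives the enone. C5 is quaternary, so no further dehydrogenation is possible.

Step 5
Reactants: 9 dimethyl 2,3,4-trimethoxy-9-oxo-6,9-dihydro-5H-benzo[7]annulene-5,5-dicarboxylate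
Product: 11 dimethyl (7R,8S)-2,3,4-trimethoxy-7,8-dimethyl-9-oxo-6,7,8,9-tetrahydro-5H-benzo[7]annulene-5,5-dicarboxylate, via bromomagnesium enolate 10 (not isolated)
Conditions: CuBr·SMe2 (5 mol%), Josiphos [1-[2-(diphenylphosphino)ferrocenyl]ethyldicyclohexylphosphine] (6 mol%, the enantiomer that delivers the (7R) product), MeMgBr (slow addition), t-BuOMe, −78 °C; then MeI, DMPU, −78 → 0 °C
Reagents that add atoms: methylmagnesium bromide, C[Mg]Br; iodomethane, CI
Why: MeMgBr transmetallates to the monovalent copper–diphosphine complex, the methylcopper species binds the C7=C8 bond of 9 while magnesium activates the C9 carbonyl, and oxidative addition at C7 to a trivalent copper intermediate followed by reductive elimination forms the C7–CH3 bond and leaves enolate 10. MeI, activated by DMPU, then alkylates 10 at C8, its only nucleophilic carbon, to form the C8–CH3 bond. The closest known reaction type is the copper/ferrocenyl diphosphine-catalysed enantioselective conjugate addition of Grignard reagents to cyclic enones with alkylation of the magnesium enolate. No ring is closed in this step. C7 is controlled by the catalyst alone, because 9 has no stereocentre and its two C5 esters are identical, so there is neither a resident bias nor a kinetic resolution. C8 is controlled by C7, the electrophile approaching the enolate face opposite the new methyl to give the trans pair; C8 stays epimerisable, so a brief DBU treatment should converge any cis isomer to the trans ketone, which is expected to be the more stable. The step needs 1,4-addition in preference to 1,2- or ester addition, which the soft copper nucleophile, −78 °C and slow Grignard addition should secure, the esters sitting on a quaternary carbon. It also needs mono-C-methylation, helped by the fact that enolisation is possible only towards C8 and by excess MeI at low temperature.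

Step 6
Reactants: 11 dimethyl (7R,8S)-2,3,4-trimethoxy-7,8-dimethyl-9-oxo-6,7,8,9-tetrahydro-5H-benzo[7]annulene-5,5-dicarboxylate
Product: 12 dimethyl (7R,8S,9R)-9-hydroxy-2,3,4-trimethoxy-7,8-dimethyl-6,7,8,9-tetrahydro-5H-benzo[7]annulene-5,5-dicarboxylate
Conditions: (S)-2-methyl-CBS-oxazaborolidine (0.2 equiv), BH3·SMe2, THF, −20 °C; MeOH quench
Reagents that add atoms: none
Why: Corey–Bakshi–Shibata reduction of an aryl alkyl ketone with the arene as the large group; the (S)-catalyst should give the (9R) carbinol, hydroxyl trans to the C8 methyl. Borane spares the methyl esters at this temperature, and the neutral medium neither epimerises C8 nor frees an alkoxide that could lactonise onto a C5 ester.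

Step 7
Reactants: 12 dimethyl (7R,8S,9R)-9-hydroxy-2,3,4-trimethoxy-7,8-dimethyl-6,7,8,9-tetrahydro-5H-benzo[7]annulene-5,5-dicarboxylate
Product: 13 dimethyl (7R,8S,9R)-9-[(tert-butyldimethylsilyl)oxy]-2,3,4-trimethoxy-7,8-dimethyl-6,7,8,9-tetrahydro-5H-benzo[7]annulene-5,5-dicarboxylate
Conditions: TBSOTf, 2,6-lutidine, CH2Cl2, −78 → 0 °C
Reagents that add atoms: tert-butyldimethylsilyl trifluoromethanesulfonate, CC(C)(C)[Si](C)(C)OS(=O)(=O)C(F)(F)F
Why: Silylation of a hindered secondary benzylic alcohol with the silyl triflate and a non-nucleophilic base. The ether protects C9–O through the hydride and base steps ahead.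

Step 8
Reactants: 13 dimethyl (7R,8S,9R)-9-[(tert-butyldimethylsilyl)oxy]-2,3,4-trimethoxy-7,8-dimethyl-6,7,8,9-tetrahydro-5H-benzo[7]annulene-5,5-dicarboxylate
Product: 14 methyl (7R,8S,9R)-9-[(tert-butyldimethylsilyl)oxy]-2,3,4-trimethoxy-7,8-dimethyl-6,7,8,9-tetrahydro-5H-benzo[7]annulene-5-carboxylate (both C5 epimers)
Conditions: LiCl, H2O, DMSO, 150 °C
Reagents that add atoms: none
Why: Krapcho dealkoxycarbonylation: chloride dealkylates one methyl ester by SN2 at the methyl group, the carboxylate loses CO2 to a benzylic ester enolate, and water protonates it. The configuration at C5 is of no consequence because C5 is quaternised again in step 11.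

Step 9
Reactants: 14 methyl (7R,8S,9R)-9-[(tert-butyldimethylsilyl)oxy]-2,3,4-trimethoxy-7,8-dimethyl-6,7,8,9-tetrahydro-5H-benzo[7]annulene-5-carboxylate
Product: 15 [(7R,8S,9R)-9-[(tert-butyldimethylsilyl)oxy]-2,3,4-trimethoxy-7,8-dimethyl-6,7,8,9-tetrahydro-5H-benzo[7]annulen-5-yl]methanol (both C5 epimers)
Conditions: i-Bu2AlH (3 equiv), CH2Cl2, −78 → 0 °C; aq. potassium sodium tartrate
Reagents that add atoms: none
Why: Full hydride reduction of the ester to the primary alcohol. Reduction followed by reoxidation is chosen over partial reduction for reliability; the silyl and aryl ethers are inert.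

Step 10
Reactants: 15 [(7R,8S,9R)-9-[(tert-butyldimethylsilyl)oxy]-2,3,4-trimethoxy-7,8-dimethyl-6,7,8,9-tetrahydro-5H-benzo[7]annulen-5-yl]methanol
Product: 16 (7R,8S,9R)-9-[(tert-butyldimethylsilyl)oxy]-2,3,4-trimethoxy-7,8-dimethyl-6,7,8,9-tetrahydro-5H-benzo[7]annulene-5-carbaldehyde (both C5 epimers)
Conditions: Dess–Martin periodinane, NaHCO3, CH2Cl2, 0 °C → rt
Reagents that add atoms: none
Why: Dess–Martin oxidation under buffered conditions should give the α-aryl aldehyde without over-oxidation. The aldehyde is used at once, and epimerisation at C5 is irrelevant.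

Step 11
Reactants: 16 (7R,8S,9R)-9-[(tert-butyldimethylsilyl)oxy]-2,3,4-trimethoxy-7,8-dimethyl-6,7,8,9-tetrahydro-5H-benzo[7]annulene-5-carbaldehyde; 17 1-methoxybut-3-en-2-one
Product: 20 (7R,8S,9R)-9-[(tert-butyldimethylsilyl)oxy]-2,3,3',4-tetramethoxy-7,8-dimethyl-6,7,8,9-tetrahydrospiro[benzo[7]annulene-5,1'-cyclohex[2]en]-4'-one (both spiro epimers), via Michael adduct 18 (not isolated), via aldol 19 (not isolated)
Conditions: 17 (2 equiv), KOH (0.3 equiv), MeOH/THF, 0 → 50 °C
Reagents that add atoms: none
Why: Robinson annulation: the aryl-stabilised enolate of 16 adds through C5 to 17 to give keto aldehyde 18. Only the methoxy-bearing α-carbon of 18 can reach the non-enolisable aldehyde in a six-membered aldol closure (19), and dehydration gives the conjugated enone. Both configurations at C5 are acceptable, and C7, C8 and C9 carry no acidic hydrogen.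

Step 12
Reactants: 20 (7R,8S,9R)-9-[(tert-butyldimethylsilyl)oxy]-2,3,3',4-tetramethoxy-7,8-dimethyl-6,7,8,9-tetrahydrospiro[benzo[7]annulene-5,1'-cyclohex[2]en]-4'-one
Product: 22 (7R,8S,9R)-9-[(tert-butyldimethylsilyl)oxy]-3'-hydroxy-2,3,4,5'-tetramethoxy-7,8-dimethyl-6,7,8,9-tetrahydrospiro[benzo[7]annulene-5,1'-cyclohexa[2,5]dien]-4'-one (both spiro epimers), via hydroperoxide 21 (not isolated)
Conditions: KOt-Bu (3 equiv), O2 (1 atm), t-BuOH/THF, 0 °C → rt; AcOH quench
Reagents that add atoms: dioxygen, O=O
Why: Base-mediated autoxidation of a ketone to a diosphenol: C5' is the only enolisable position of 20, its potassium enolate captures O2 to give hydroperoxide 21, and 21 loses water under the basic conditions to the 4',5'-dione, which enolises to 22.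

Step 13
Reactants: 22 (7R,8S,9R)-9-[(tert-butyldimethylsilyl)oxy]-3'-hydroxy-2,3,4,5'-tetramethoxy-7,8-dimethyl-6,7,8,9-tetrahydrospiro[benzo[7]annulene-5,1'-cyclohexa[2,5]dien]-4'-one
Product: 23 (7R,8S,9R)-9-[(tert-butyldimethylsilyl)oxy]-2,3,3',4,5'-pentamethoxy-7,8-dimethyl-6,7,8,9-tetrahydrospiro[benzo[7]annulene-5,1'-cyclohexa[2,5]dien]-4'-one
Conditions: Me2SO4, K2CO3, acetone, reflux
Reagents that add atoms: dimethyl sulfate, COS(=O)(=O)OC
Why: Williamson-type O-methylation of the acidic diosphenol hydroxyl with a hard methylating agent; C-alkylation at C6' would be next to the quaternary carbon and is disfavoured. Ring C becomes symmetric, so the two spiro epimers converge to one compound.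

Step 14
Reactants: 23 (7R,8S,9R)-9-[(tert-butyldimethylsilyl)oxy]-2,3,3',4,5'-pentamethoxy-7,8-dimethyl-6,7,8,9-tetrahydrospiro[benzo[7]annulene-5,1'-cyclohexa[2,5]dien]-4'-one
Product: 24 (7R,8S,9R)-9-hydroxy-2,3,3',4,5'-pentamethoxy-7,8-dimethyl-6,7,8,9-tetrahydrospiro[benzo[7]annulene-5,1'-cyclohexa[2,5]dien]-4'-one
Conditions: HF·pyridine, THF/pyridine, 0 °C → rt
Reagents that add atoms: none
Why: Fluoride cleavage of the silyl ether, driven by Si–F bond formation. The buffered acidic reagent is chosen over basic fluoride so that no C9 alkoxide is formed that could add to the dienone.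

Step 15
Reactants: 24 (7R,8S,9R)-9-hydroxy-2,3,3',4,5'-pentamethoxy-7,8-dimethyl-6,7,8,9-tetrahydrospiro[benzo[7]annulene-5,1'-cyclohexa[2,5]dien]-4'-one
Product: 25 (7R,8S,9R)-2,3,3',4,5'-pentamethoxy-7,8-dimethyl-4'-oxo-6,7,8,9-tetrahydrospiro[benzo[7]annulene-5,1'-cyclohexa[2,5]dien]-9-yl acetate
Conditions: Ac2O, pyridine, DMAP (cat.), CH2Cl2, rt
Reagents that add atoms: acetic anhydride, CC(=O)OC(C)=O
Why: Nucleophile-catalysed acylation of the secondary benzylic alcohol. No stereocentre is touched and the dienone is inert to these conditions.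

## Compound list

1 | 1-bromo-2,3,4-trimethoxybenzene | COc1ccc(Br)c(OC)c1OC | starting material
2 | dimethyl malonate | COC(=O)CC(=O)OC | starting material
3 | dimethyl 2-(2,3,4-trimethoxyphenyl)malonate | COC(=O)C(C(=O)OC)c1ccc(OC)c(OC)c1OC | intermediate
4 | tert-butyl 4-bromobutanoate | CC(C)(C)OC(=O)CCCBr | starting material
5 | 4-tert-butyl 1,1-dimethyl 1-(2,3,4-trimethoxyphenyl)butane-1,1,4-tricarboxylate | COC(=O)C(CCCC(=O)OC(C)(C)C)(C(=O)OC)c1ccc(OC)c(OC)c1OC | intermediate
6 | 5,5-bis(methoxycarbonyl)-5-(2,3,4-trimethoxyphenyl)pentanoic acid | COC(=O)C(CCCC(=O)O)(C(=O)OC)c1ccc(OC)c(OC)c1OC | intermediate (not isolated)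
7 | dimethyl 2,3,4-trimethoxy-9-oxo-6,7,8,9-tetrahydro-5H-benzo[7]annulene-5,5-dicarboxylate | COC(=O)C1(C(=O)OC)CCCC(=O)c2cc(OC)c(OC)c(OC)c12 | intermediate
8 | dimethyl 2,3,4-trimethoxy-9-[(trimethylsilyl)oxy]-6,7-dihydro-5H-benzo[7]annulene-5,5-dicarboxylate | COC(=O)C1(C(=O)OC)CCC=C(O[Si](C)(C)C)c2cc(OC)c(OC)c(OC)c12 | intermediate (not isolated)
9 | dimethyl 2,3,4-trimethoxy-9-oxo-6,9-dihydro-5H-benzo[7]annulene-5,5-dicarboxylate | COC(=O)C1(C(=O)OC)CC=CC(=O)c2cc(OC)c(OC)c(OC)c12 | intermediate
10 | dimethyl (7R)-9-[(bromomagnesio)oxy]-2,3,4-trimethoxy-7-methyl-6,7-dihydro-5H-benzo[7]annulene-5,5-dicarboxylate | COC(=O)C1(C(=O)OC)C[C@@H](C)C=C(O[Mg]Br)c2cc(OC)c(OC)c(OC)c12 | intermediate (not isolated)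
11 | dimethyl (7R,8S)-2,3,4-trimethoxy-7,8-dimethyl-9-oxo-6,7,8,9-tetrahydro-5H-benzo[7]annulene-5,5-dicarboxylate | COC(=O)C1(C(=O)OC)C[C@@H](C)[C@H](C)C(=O)c2cc(OC)c(OC)c(OC)c12 | intermediate
12 | dimethyl (7R,8S,9R)-9-hydroxy-2,3,4-trimethoxy-7,8-dimethyl-6,7,8,9-tetrahydro-5H-benzo[7]annulene-5,5-dicarboxylate | COC(=O)C1(C(=O)OC)C[C@@H](C)[C@H](C)[C@@H](O)c2cc(OC)c(OC)c(OC)c12 | intermediate
13 | dimethyl (7R,8S,9R)-9-[(tert-butyldimethylsilyl)oxy]-2,3,4-trimethoxy-7,8-dimethyl-6,7,8,9-tetrahydro-5H-benzo[7]annulene-5,5-dicarboxylate | COC(=O)C1(C(=O)OC)C[C@@H](C)[C@H](C)[C@@H](O[Si](C)(C)C(C)(C)C)c2cc(OC)c(OC)c(OC)c12 | intermediate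
14 | methyl (7R,8S,9R)-9-[(tert-butyldimethylsilyl)oxy]-2,3,4-trimethoxy-7,8-dimethyl-6,7,8,9-tetrahydro-5H-benzo[7]annulene-5-carboxylate (both C5 epimers) | COC(=O)C1C[C@@H](C)[C@H](C)[C@@H](O[Si](C)(C)C(C)(C)C)c2cc(OC)c(OC)c(OC)c12 | intermediate
15 | [(7R,8S,9R)-9-[(tert-butyldimethylsilyl)oxy]-2,3,4-trimethoxy-7,8-dimethyl-6,7,8,9-tetrahydro-5H-benzo[7]annulen-5-yl]methanol (both C5 epimers) | OCC1C[C@@H](C)[C@H](C)[C@@H](O[Si](C)(C)C(C)(C)C)c2cc(OC)c(OC)c(OC)c12 | intermediate
16 | (7R,8S,9R)-9-[(tert-butyldimethylsilyl)oxy]-2,3,4-trimethoxy-7,8-dimethyl-6,7,8,9-tetrahydro-5H-benzo[7]annulene-5-carbaldehyde (both C5 epimers) | O=CC1C[C@@H](C)[C@H](C)[C@@H](O[Si](C)(C)C(C)(C)C)c2cc(OC)c(OC)c(OC)c12 | intermediate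
17 | 1-methoxybut-3-en-2-one | COCC(=O)C=C | starting material
18 | (7R,8S,9R)-9-[(tert-butyldimethylsilyl)oxy]-2,3,4-trimethoxy-5-(4-methoxy-3-oxobutyl)-7,8-dimethyl-6,7,8,9-tetrahydro-5H-benzo[7]annulene-5-carbaldehyde (both C5 epimers) | COCC(=O)CCC1(C=O)C[C@@H](C)[C@H](C)[C@@H](O[Si](C)(C)C(C)(C)C)c2cc(OC)c(OC)c(OC)c12 | intermediate (not isolated)
19 | (7R,8S,9R)-9-[(tert-butyldimethylsilyl)oxy]-2'-hydroxy-2,3,3',4-tetramethoxy-7,8-dimethyl-6,7,8,9-tetrahydrospiro[benzo[7]annulene-5,1'-cyclohexan]-4'-one (isomers at C5, C2' and C3') | COC1C(O)C2(CCC1=O)C[C@@H](C)[C@H](C)[C@@H](O[Si](C)(C)C(C)(C)C)c1cc(OC)c(OC)c(OC)c12 | intermediate (not isolated)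
20 | (7R,8S,9R)-9-[(tert-butyldimethylsilyl)oxy]-2,3,3',4-tetramethoxy-7,8-dimethyl-6,7,8,9-tetrahydrospiro[benzo[7]annulene-5,1'-cyclohex[2]en]-4'-one (both spiro epimers) | COC1=CC2(CCC1=O)C[C@@H](C)[C@H](C)[C@@H](O[Si](C)(C)C(C)(C)C)c1cc(OC)c(OC)c(OC)c12 | intermediate
21 | (7R,8S,9R)-9-[(tert-butyldimethylsilyl)oxy]-5'-hydroperoxy-2,3,3',4-tetramethoxy-7,8-dimethyl-6,7,8,9-tetrahydrospiro[benzo[7]annulene-5,1'-cyclohex[2]en]-4'-one (mixture of isomers) | COC1=CC2(CC(OO)C1=O)C[C@@H](C)[C@H](C)[C@@H](O[Si](C)(C)C(C)(C)C)c1cc(OC)c(OC)c(OC)c12 | intermediate (not isolated)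
22 | (7R,8S,9R)-9-[(tert-butyldimethylsilyl)oxy]-3'-hydroxy-2,3,4,5'-tetramethoxy-7,8-dimethyl-6,7,8,9-tetrahydrospiro[benzo[7]annulene-5,1'-cyclohexa[2,5]dien]-4'-one (both spiro epimers) | COC1=CC2(C=C(O)C1=O)C[C@@H](C)[C@H](C)[C@@H](O[Si](C)(C)C(C)(C)C)c1cc(OC)c(OC)c(OC)c12 | intermediate
23 | (7R,8S,9R)-9-[(tert-butyldimethylsilyl)oxy]-2,3,3',4,5'-pentamethoxy-7,8-dimethyl-6,7,8,9-tetrahydrospiro[benzo[7]annulene-5,1'-cyclohexa[2,5]dien]-4'-one | COC1=CC2(C=C(OC)C1=O)C[C@@H](C)[C@H](C)[C@@H](O[Si](C)(C)C(C)(C)C)c1cc(OC)c(OC)c(OC)c12 | intermediate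
24 | (7R,8S,9R)-9-hydroxy-2,3,3',4,5'-pentamethoxy-7,8-dimethyl-6,7,8,9-tetrahydrospiro[benzo[7]annulene-5,1'-cyclohexa[2,5]dien]-4'-one | COC1=CC2(C=C(OC)C1=O)C[C@@H](C)[C@H](C)[C@@H](O)c1cc(OC)c(OC)c(OC)c12 | intermediate
25 | (7R,8S,9R)-2,3,3',4,5'-pentamethoxy-7,8-dimethyl-4'-oxo-6,7,8,9-tetrahydrospiro[benzo[7]annulene-5,1'-cyclohexa[2,5]dien]-9-yl acetate | COC1=CC2(C=C(OC)C1=O)C[C@@H](C)[C@H](C)[C@@H](OC(C)=O)c1cc(OC)c(OC)c(OC)c12 | target

## Step count and least certain steps

Total step count: 15. Longest linear sequence: 15 steps (1 → 25); the route is linear, with 2, 4 and 17 entering as reagent-sized fragments.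

**Step 5 (key step).** The enone is cross-conjugated with an electron-rich arene and may react slowly, which would let 1,2-addition or ester attack compete. Facial selection by the catalyst may be incomplete on this new ring type. The magnesium enolate may alkylate sluggishly, allowing proton exchange, double methylation at C8 or attack of the enolate on a C5 ester. Fallback, from 9 back to 11: the two bond formations are separated. The copper-catalysed conjugate methylation is quenched with aqueous NH4Cl to give dimethyl (7R)-2,3,4-trimethoxy-7-methyl-9-oxo-6,7,8,9-tetrahydro-5H-benzo[7]annulene-5,5-dicarboxylate F1, which is purified and enriched by crystallisation if needed. F1 is then converted into its lithium enolate (LiN(SiMe3)2, THF, −78 °C) and methylated with MeI, and C8 is equilibrated with DBU to give 11.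

**Step 6.** The catalyst's preference may oppose the intrinsic facial bias of the ring (a mismatched pair) and lower the selectivity at C9, and any alkoxide formed on work-up could close a bridged lactone onto a C5 ester. Fallback, from 11 back to 12: substrate-controlled reduction with the bulky hydride LiBH(s-Bu)3 at −78 °C, expected to attack anti to the C8 methyl, gives dimethyl (7R,8S,9S)-9-hydroxy-2,3,4-trimethoxy-7,8-dimethyl-6,7,8,9-tetrahydro-5H-benzo[7]annulene-5,5-dicarboxylate F2. Mitsunobu inversion (4-nitrobenzoic acid, PPh3, DIAD, THF) gives dimethyl (7R,8S,9R)-2,3,4-trimethoxy-7,8-dimethyl-9-[(4-nitrobenzoyl)oxy]-6,7,8,9-tetrahydro-5H-benzo[7]annulene-5,5-dicarboxylate F3, and brief methanolysis (K2CO3, MeOH, 0 °C) gives 12.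

**Step 11.** The Michael addition has to form a quaternary carbon beside the C4 methoxy group. It may be slow or reversible, while the vinyl ketone polymerises and the hindered aldehyde suffers base-induced deformylation. Fallback, from 16 back to 18 and then 20: the aldehyde is converted (TMSOTf, Et3N, CH2Cl2) into tert-butyl{[(7R,8S,9R)-2,3,4-trimethoxy-7,8-dimethyl-5-{[(trimethylsilyl)oxy]methylidene}-6,7,8,9-tetrahydro-5H-benzo[7]annulen-9-yl]oxy}dimethylsilane F4. F4 undergoes a Lewis-acid-promoted Mukaiyama–Michael addition to 17 (Sc(OTf)3 cat., CH2Cl2, −40 °C) to give keto aldehyde 18 after work-up. 18 is then cyclised in a separate operation (pyrrolidine, AcOH, toluene, 60 °C) to 20.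

**Step 12.** Oxygenation of the enolate may not stop at the diosphenol; the electron-rich diosphenolate can take up more oxygen and undergo C4'–C5' cleavage. Fallback, from 20 back to 22: the enolate (KN(SiMe3)2, THF, −78 °C) is hydroxylated with 2-(phenylsulfonyl)-3-phenyloxaziridine to give (7R,8S,9R)-9-[(tert-butyldimethylsilyl)oxy]-5'-hydroxy-2,3,3',4-tetramethoxy-7,8-dimethyl-6,7,8,9-tetrahydrospiro[benzo[7]annulene-5,1'-cyclohex[2]en]-4'-one F5. Swern oxidation (DMSO, (COCl)2, Et3N, −78 °C) then gives the dione, which enolises to 22.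

## Further compounds

F1 | step 5 | dimethyl (7R)-2,3,4-trimethoxy-7-methyl-9-oxo-6,7,8,9-tetrahydro-5H-benzo[7]annulene-5,5-dicarboxylate | COC(=O)C1(C(=O)OC)C[C@@H](C)CC(=O)c2cc(OC)c(OC)c(OC)c12
F2 | step 6 | dimethyl (7R,8S,9S)-9-hydroxy-2,3,4-trimethoxy-7,8-dimethyl-6,7,8,9-tetrahydro-5H-benzo[7]annulene-5,5-dicarboxylate | COC(=O)C1(C(=O)OC)C[C@@H](C)[C@H](C)[C@H](O)c2cc(OC)c(OC)c(OC)c12
F3 | step 6 | dimethyl (7R,8S,9R)-2,3,4-trimethoxy-7,8-dimethyl-9-[(4-nitrobenzoyl)oxy]-6,7,8,9-tetrahydro-5H-benzo[7]annulene-5,5-dicarboxylate | COC(=O)C1(C(=O)OC)C[C@@H](C)[C@H](C)[C@@H](OC(=O)c3ccc(cc3)[N+](=O)[O-])c2cc(OC)c(OC)c(OC)c12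
F4 | step 11 | tert-butyl{[(7R,8S,9R)-2,3,4-trimethoxy-7,8-dimethyl-5-{[(trimethylsilyl)oxy]methylidene}-6,7,8,9-tetrahydro-5H-benzo[7]annulen-9-yl]oxy}dimethylsilane | C[Si](C)(C)OC=C1C[C@@H](C)[C@H](C)[C@@H](O[Si](C)(C)C(C)(C)C)c2cc(OC)c(OC)c(OC)c12
F5 | step 12 | (7R,8S,9R)-9-[(tert-butyldimethylsilyl)oxy]-5'-hydroxy-2,3,3',4-tetramethoxy-7,8-dimethyl-6,7,8,9-tetrahydrospiro[benzo[7]annulene-5,1'-cyclohex[2]en]-4'-one | COC1=CC2(CC(O)C1=O)C[C@@H](C)[C@H](C)[C@@H](O[Si](C)(C)C(C)(C)C)c1cc(OC)c(OC)c(OC)c12
A1 | alternative 1 | (5R,7R,8S,9R)-9-[(tert-butyldimethylsilyl)oxy]-2,3,3',4-tetramethoxy-7,8-dimethyl-6,7,8,9-tetrahydrospiro[benzo[7]annulene-5,1'-cyclohex[2]en]-4'-one | COC1=C[C@@]2(CCC1=O)C[C@@H](C)[C@H](C)[C@@H](O[Si](C)(C)C(C)(C)C)c1cc(OC)c(OC)c(OC)c12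
A2 | alternative 2 | 2-(2-diazoacetyl)-3,4,5-trimethoxybenzaldehyde | O=Cc1cc(OC)c(OC)c(OC)c1C(=O)C=[N+]=[N-]
A3 | alternative 2 | 5,6,7-trimethoxy-2-benzopyrylium-4-olate | [O-]c1c[o+]cc2cc(OC)c(OC)c(OC)c12
A4 | alternative 2 | (E)-3-(but-2-enoyl)oxazolidin-2-one | C/C=C/C(=O)N1CCOC1=O
A5 | alternative 2 | 6,9-epoxy-2,3,4-trimethoxy-7-methyl-8-(2-oxooxazolidine-3-carbonyl)-6,7,8,9-tetrahydro-5H-benzo[7]annulen-5-one (8-endo acyl, 7-exo methyl, absolute configuration as drawn) | O=C1[C@@H]2[C@@H](C)[C@H](C(=O)N3CCOC3=O)[C@@H](O2)c2cc(OC)c(OC)c(OC)c12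
A6 | alternative 3 | 3,4,5-trimethoxy-2-(trimethylsilyl)phenyl trifluoromethanesulfonate | COc1cc(OS(=O)(=O)C(F)(F)F)c([Si](C)(C)C)c(OC)c1OC
A7 | alternative 3 | 3,4,5-trimethoxybenzyne | COC1=CC#CC(OC)=C1OC
A8 | alternative 3 | methyl (4R,5S)-4,5-dimethyl-2-oxocyclopentane-1-carboxylate | COC(=O)C1C(=O)C[C@@H](C)[C@@H]1C
A9 | alternative 3 | methyl (7R,8S,9R)-2,3,4-trimethoxy-7,8-dimethyl-5-oxo-6,7,8,9-tetrahydro-5H-benzo[7]annulene-9-carboxylate | O=C1C[C@@H](C)[C@H](C)[C@@H](C(=O)OC)c2cc(OC)c(OC)c(OC)c12
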